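**Retrosynthetic overview**

- Target 10 is an all-(−)-epicatechin tetramer linked (4β→6), (4β→8), (4β→6) from the top unit down. All twelve rings and every C2/C3 stereocentre come intact from (−)-epicatechin, so no ring is formed in the route.
- Each interflavan C4–aryl bond is traced back to a C4–O bond: a 4β-(2-ethoxyethyl) ether made by oxidative C4–H etherification (DDQ/alcohol) is the electrophile. This C–O bond formation is the strategic step and is run three times: on the monomer, then (new) at the lower end of the dimer and of the trimer.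
- Regiocontrol comes from bromine at C8. The top, second and bottom units enter as the 8-bromide (attack forced to C6, top unit capped). The third unit enters unblocked, reacts at C8 and is then capped by the chain itself.
- Order of assembly, top-down: top unit + second unit (4β→6), oxidise, + third unit (4β→8), oxidise, + bottom unit (4β→6). One hydrogenolysis then removes 16 benzyl groups and 3 bromine atoms.

Assumption: (−)-epicatechin is taken as the cheap commercial chiral-pool material; reagents are named with SMILES on their own line and are not numbered; the four flavan units are called top, second, third and bottom (the bottom unit keeps the C4 methylene).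

**Step 1**
Reactants: 1 (−)-epicatechin
Product: 2 5,7,3',4'-tetra-O-benzyl-(−)-epicatechin (3-OH free)
Conditions: BnBr (4.4 equiv), K2CO3 (5 equiv), degassed DMF, 0 °C → rt, 24 h, N2
Reagents that add atoms: benzyl bromide, BrCc1ccccc1
Why: Williamson ether synthesis: K2CO3 deprotonates only the four phenols (the secondary 3-OH is far less acidic), which are O-benzylated; no stereocentre is touched, and the cold, oxygen-free start limits C2 epimerisation.

**Step 2**
Reactants: 2 5,7,3',4'-tetra-O-benzyl-(−)-epicatechin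
Product: 3 8-bromo-5,7,3',4'-tetra-O-benzyl-(−)-epicatechin
Conditions: NBS (1.0 equiv), CH2Cl2, −78 °C → rt
Reagents that add atoms: N-bromosuccinimide, O=C1CCC(=O)N1Br
Why: Electrophilic aromatic bromination: ring A is the most electron-rich arene and reacts once with one equivalent of NBS at C8, the position flanked by the ring oxygen and one benzyloxy group, rather than at C6 between two benzyloxy groups.

**Step 3**
Reactants: 3 8-bromo-5,7,3',4'-tetra-O-benzyl-(−)-epicatechin
Product: 4 8-bromo-4β-(2-ethoxyethoxy)-5,7,3',4'-tetra-O-benzyl-(−)-epicatechin (C4–O trans to 3-OH)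
Conditions: DDQ (2 equiv), EtOCH2CH2OH (10 equiv), CH2Cl2, rt; aq NaHCO3
Reagents that add atoms: 2-ethoxyethanol, CCOCCO
Why: Oxidative benzylic C–H etherification (DDQ hydride abstraction, then capture by the alcohol): only the C4–H aligned with the trioxygenated ring A is removed, and the alcohol adds trans to the 3-OH and 2-aryl groups, so the new C4–O stereocentre is 4β.

**Step 4**
Reactants: 4 8-bromo-4β-(2-ethoxyethoxy)-5,7,3',4'-tetra-O-benzyl-(−)-epicatechin; 3 8-bromo-5,7,3',4'-tetra-O-benzyl-(−)-epicatechin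
Product: 5 [8-bromo-5,7,3',4'-tetra-O-benzylepicatechin]-(4β→6)-[8-bromo-5,7,3',4'-tetra-O-benzylepicatechin] (dibromo dimer)
Conditions: Me3SiOTf (0.2 equiv), 4 Å molecular sieves, CH2Cl2, −78 → −30 °C, the ether added over 2 h into a fourfold excess of the bromide nucleophile (excess recovered); aq NaHCO3
Reagents that add atoms: none
Why: SN1-type Friedel–Crafts alkylation (interflavan bond formation): Me3SiOTf ionises the C4–O bond of 4 and the only open nucleophilic site of 3, C6 (C8 carries Br), attacks anti to the pseudo-axial 3-OH, which sets the C4 stereocentre of the top unit as 4β (2,3-cis-3,4-trans), while slow addition of 4 into excess 3 keeps the free C6–H of 4 from competing.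

**Step 5**
Reactants: 5 dibromo dimer
Product: 6 dibromo dimer carrying a 4β-(2-ethoxyethoxy) group at C4 of its lower unit (trans to the 3-OH there)
Conditions: DDQ (2.5 equiv), EtOCH2CH2OH (15 equiv), CH2Cl2, rt → 35 °C, dark; aq NaHCO3
Reagents that add atoms: 2-ethoxyethanol, CCOCCO
Why: Proposed new method: lower-end-selective oxidative C4–H etherification of an oligomeric flavan — DDQ should take hydride only from the C4 methylene of the lower unit, whose pseudo-axial C–H overlaps with its trioxygenated ring A (the 8-bromine only slows this, as in step 3), while the tertiary interflavan C4–H of the upper unit is quasi-equatorial (its 4β-aryl group is quasi-axial), lies close to the planes of both flanking arenes and is screened by two ortho benzyloxy groups, and the alcohol then adds trans to the 3-OH to give the 4β ether; the closest known reaction type is the DDQ/alcohol benzylic C4-alkoxylation of monomeric benzylated flavan-3-ols (step 3), which to my knowledge has not been used to re-activate a 4→6-linked, bromine-capped oligomer with free 3-OH groups.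

**Step 6**
Reactants: 6 C4-activated dibromo dimer; 2 5,7,3',4'-tetra-O-benzyl-(−)-epicatechin
Product: 7 [8-bromo-tetra-O-benzylepicatechin]-(4β→6)-[8-bromo-tetra-O-benzylepicatechin]-(4β→8)-[tetra-O-benzylepicatechin] (dibromo trimer)
Conditions: Me3SiOTf (0.2 equiv), 4 Å molecular sieves, CH2Cl2, −78 → −40 °C, threefold excess of the bromine-free nucleophile; aq NaHCO3
Reagents that add atoms: none
Why: SN1-type Friedel–Crafts alkylation: the ionised C4 of the lower unit of 6 is attacked by C8 of 2, its most nucleophilic and least hindered ring-A position, anti to the 3-OH, which sets the C4 stereocentre of the second unit as 4β and leaves the third unit capped at C8 by the chain itself.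

**Step 7**
Reactants: 7 dibromo trimer
Product: 8 dibromo trimer carrying a 4β-(2-ethoxyethoxy) group at C4 of its lowest unit (trans to the 3-OH there)
Conditions: DDQ (2 equiv), EtOCH2CH2OH (15 equiv), CH2Cl2, rt, dark; aq NaHCO3
Reagents that add atoms: 2-ethoxyethanol, CCOCCO
Why: Proposed new method: the same lower-end-selective oxidative C4–H etherification as in step 5, now on the trimer — only the C4 methylene of the lowest unit has a pseudo-axial C–H aligned with an electron-rich ring A (no bromine here, so faster than in step 5), the two tertiary interflavan C4–H bonds are quasi-equatorial and screened, and the alcohol adds trans to the 3-OH to give the 4β ether; closest known reaction type: DDQ/alcohol C4-alkoxylation of monomeric benzylated flavan-3-ols.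

**Step 8**
Reactants: 8 C4-activated dibromo trimer; 3 8-bromo-5,7,3',4'-tetra-O-benzyl-(−)-epicatechin
Product: 9 [8-bromo-tetra-O-benzylepicatechin]-(4β→6)-[8-bromo-tetra-O-benzylepicatechin]-(4β→8)-[tetra-O-benzylepicatechin]-(4β→6)-[8-bromo-tetra-O-benzylepicatechin] (tribromo hexadeca-O-benzyl tetramer)
Conditions: Me3SiOTf (0.3 equiv), 4 Å molecular sieves, CH2Cl2, −78 → −20 °C, the ether added over 2 h into a fivefold excess of the bromide nucleophile (excess recovered); aq NaHCO3
Reagents that add atoms: none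
Why: SN1-type Friedel–Crafts alkylation: the ionised C4 of the third unit is taken by C6 of 3 (C8 blocked by Br) anti to the 3-OH, setting the last C4 stereocentre as 4β, and the remaining C6–H sites of 8 are more hindered than that of 3 and are outcompeted by its fivefold excess.

**Step 9**
Reactants: 9 tribromo hexadeca-O-benzyl tetramer
Product: 10 epicatechin-(4β→6)-epicatechin-(4β→8)-epicatechin-(4β→6)-epicatechin (CNP0120618.1)
Conditions: H2 (1 atm), Pd(OH)2/C, NaOAc (3.3 equiv), THF/MeOH/H2O 20:1:1, rt; Celite, Sephadex LH-20, lyophilise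
Reagents that add atoms: none
Why: Catalytic hydrogenolysis with hydrodebromination: Pd(OH)2/C cleaves all sixteen O-benzyl groups and the three aryl C–Br bonds in one operation, NaOAc takes up the HBr that would otherwise endanger the acid-labile interflavan bonds, and no stereocentre is involved.

**Compound list**

1 | (−)-epicatechin, (2R,3R)-2-(3,4-dihydroxyphenyl)chromane-3,5,7-triol | Oc1cc(O)c2c(c1)O[C@H](c1ccc(O)c(O)c1)[C@H](O)C2 | starting material
2 | 5,7,3',4'-tetra-O-benzyl-(−)-epicatechin (2R,3R; 3-OH free) | c1ccccc1COc2cc(OCc3ccccc3)c3c(c2)O[C@H](c2ccc(OCc4ccccc4)c(OCc4ccccc4)c2)[C@H](O)C3 | intermediate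
3 | 8-bromo-5,7,3',4'-tetra-O-benzyl-(−)-epicatechin (2R,3R) | c1ccccc1COc2cc(OCc3ccccc3)c3c(c2Br)O[C@H](c2ccc(OCc4ccccc4)c(OCc4ccccc4)c2)[C@H](O)C3 | intermediate
4 | 8-bromo-4β-(2-ethoxyethoxy)-5,7,3',4'-tetra-O-benzyl-(−)-epicatechin (2,3-cis-3,4-trans) | c1ccccc1COc2cc(OCc3ccccc3)c3c(c2Br)O[C@H](c2ccc(OCc4ccccc4)c(OCc4ccccc4)c2)[C@H](O)[C@H]3OCCOCC | intermediate
5 | [8-bromo-tetra-O-benzylepicatechin]-(4β→6)-[8-bromo-tetra-O-benzylepicatechin] (dibromo dimer) | c1ccccc1COc2cc(OCc3ccccc3)c3c(c2Br)O[C@H](c2ccc(OCc4ccccc4)c(OCc4ccccc4)c2)[C@H](O)[C@H]3c2c(OCc4ccccc4)c(Br)c3c(c2OCc4ccccc4)C[C@@H](O)[C@@H](c2ccc(OCc4ccccc4)c(OCc4ccccc4)c2)O3 | intermediate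
6 | dibromo dimer carrying 4β-(2-ethoxyethoxy) at C4 of its lower unit | c1ccccc1COc2cc(OCc3ccccc3)c3c(c2Br)O[C@H](c2ccc(OCc4ccccc4)c(OCc4ccccc4)c2)[C@H](O)[C@H]3c2c(OCc4ccccc4)c(Br)c3c(c2OCc4ccccc4)[C@H](OCCOCC)[C@@H](O)[C@@H](c2ccc(OCc4ccccc4)c(OCc4ccccc4)c2)O3 | intermediate
7 | [8-bromo-tetra-O-benzylepicatechin]-(4β→6)-[8-bromo-tetra-O-benzylepicatechin]-(4β→8)-[tetra-O-benzylepicatechin] (dibromo trimer) | c1ccccc1COc2cc(OCc3ccccc3)c3c(c2Br)O[C@H](c2ccc(OCc4ccccc4)c(OCc4ccccc4)c2)[C@H](O)[C@H]3c2c(OCc4ccccc4)c(Br)c3c(c2OCc4ccccc4)[C@H](c5c(OCc4ccccc4)cc(OCc4ccccc4)c6c5O[C@H](c5ccc(OCc4ccccc4)c(OCc4ccccc4)c5)[C@H](O)C6)[C@@H](O)[C@@H](c2ccc(OCc4ccccc4)c(OCc4ccccc4)c2)O3 | intermediate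
8 | dibromo trimer carrying 4β-(2-ethoxyethoxy) at C4 of its lowest unit | c1ccccc1COc2cc(OCc3ccccc3)c3c(c2Br)O[C@H](c2ccc(OCc4ccccc4)c(OCc4ccccc4)c2)[C@H](O)[C@H]3c2c(OCc4ccccc4)c(Br)c3c(c2OCc4ccccc4)[C@H](c5c(OCc4ccccc4)cc(OCc4ccccc4)c6c5O[C@H](c5ccc(OCc4ccccc4)c(OCc4ccccc4)c5)[C@H](O)[C@H]6OCCOCC)[C@@H](O)[C@@H](c2ccc(OCc4ccccc4)c(OCc4ccccc4)c2)O3 | intermediate
9 | [8-bromo-tetra-O-benzylepicatechin]-(4β→6)-[8-bromo-tetra-O-benzylepicatechin]-(4β→8)-[tetra-O-benzylepicatechin]-(4β→6)-[8-bromo-tetra-O-benzylepicatechin] (tribromo hexadeca-O-benzyl tetramer) | c1ccccc1COc2cc(OCc3ccccc3)c3c(c2Br)O[C@H](c2ccc(OCc4ccccc4)c(OCc4ccccc4)c2)[C@H](O)[C@H]3c2c(OCc4ccccc4)c(Br)c3c(c2OCc4ccccc4)[C@H](c5c(OCc4ccccc4)cc(OCc4ccccc4)c6c5O[C@H](c5ccc(OCc4ccccc4)c(OCc4ccccc4)c5)[C@H](O)[C@H]6c5c(OCc4ccccc4)c(Br)c6c(c5OCc4ccccc4)C[C@@H](O)[C@@H](c5ccc(OCc4ccccc4)c(OCc4ccccc4)c5)O6)[C@@H](O)[C@@H](c2ccc(OCc4ccccc4)c(OCc4ccccc4)c2)O3 | intermediate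
10 | epicatechin-(4β→6)-epicatechin-(4β→8)-epicatechin-(4β→6)-epicatechin (CNP0120618.1) | Oc1cc(O)c2c(c1)O[C@H](c1ccc(O)c(O)c1)[C@H](O)[C@H]2c1c(O)cc2c(c1O)[C@H](c1c(O)cc(O)c3c1O[C@H](c1ccc(O)c(O)c1)[C@H](O)[C@H]3c1c(O)cc3c(c1O)C[C@@H](O)[C@@H](c1ccc(O)c(O)c1)O3)[C@@H](O)[C@@H](c1ccc(O)c(O)c1)O2 | target

Total step count: 9. Longest linear sequence: 9 steps (1 → 10; 2 and 3 are drawn again from the same line as building blocks).

**Three steps most likely to fail**

Step 5 (the proposed new method; step 7 uses it again on an easier, bromine-free ring). The risk is slow hydride abstraction on the brominated, fully substituted ring A, or attack at the interflavan C–H. The fallback is known chemistry, with hard/soft orthogonal C4–O and C4–S leaving groups. It sets out from 4 and comes back at 7, bypassing 5 and 6. Compound 4 is treated with 2,6-dimethylbenzenethiol and BF3·OEt2 (CH2Cl2, −78 °C) to give 8-bromo-4β-(2,6-dimethylphenylsulfanyl)-5,7,3',4'-tetra-O-benzylepicatechin F1. F1 (excess) then serves as the C6 nucleophile towards a second portion of 4 with BF3·OEt2 at −78 °C, where the hard Lewis acid ionises only the C4–O ether. This gives the dimer thioether [8-bromo-tetra-O-benzylepicatechin]-(4β→6)-[8-bromo-4β-(2,6-dimethylphenylsulfanyl)-tetra-O-benzylepicatechin] F2. F2 is ionised with the thiophile AgBF4 (THF/CH2Cl2, 4 Å molecular sieves, −20 °C) in the presence of a threefold excess of 2 to give 7.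

Step 8. The risk is that the trimeric electrophile meets only the hindered C6 of 3 and reacts instead at its own free C6–H sites. The fallback makes the last bond the easier 4β→8 one by a two-plus-two union. It sets out from 6 (its partner is built from 2 and 3) and comes back at 9, and it also spares step 7.
- Compound 2 with DDQ/2-ethoxyethanol (CH2Cl2, rt) gives 4β-(2-ethoxyethoxy)-5,7,3',4'-tetra-O-benzylepicatechin F3.
- NIS (CH2Cl2, 0 °C) iodinates C8 to give 8-iodo-4β-(2-ethoxyethoxy)-5,7,3',4'-tetra-O-benzylepicatechin F4, an iodine cap that can be told apart from bromine.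
- F4 and excess 3 with Me3SiOTf (−78 °C) give [8-iodo-tetra-O-benzylepicatechin]-(4β→6)-[8-bromo-tetra-O-benzylepicatechin] F5.
- Selective iodine–magnesium exchange (i-PrMgCl·LiCl in excess to cover the two free hydroxyl groups, THF, −20 °C; MeOH), which leaves the aryl bromide alone, gives [tetra-O-benzylepicatechin]-(4β→6)-[8-bromo-tetra-O-benzylepicatechin] F6.
- Compound 6 and F6 with Me3SiOTf (−78 → −40 °C) then couple through the free C8 of the upper unit of F6 to give 9.

Step 9. The risk is incomplete removal of sixteen benzyl groups next to three C–Br bonds, with HBr and long reaction times endangering the interflavan bonds. The fallback separates dehalogenation from debenzylation; it sets out from 9 and comes back at 10. Bromine–lithium exchange (n-BuLi in excess to cover the four free hydroxyl groups, THF, −78 °C; MeOH) gives the bromine-free hexadeca-O-benzyl tetramer F7. Halide-free hydrogenolysis (H2, Pd(OH)2/C, THF/MeOH/H2O, rt) then gives 10.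

**Further compounds**

F1 | step 5 | 8-bromo-4β-(2,6-dimethylphenylsulfanyl)-5,7,3',4'-tetra-O-benzylepicatechin | c1ccccc1COc2cc(OCc3ccccc3)c3c(c2Br)O[C@H](c2ccc(OCc4ccccc4)c(OCc4ccccc4)c2)[C@H](O)[C@H]3Sc2c(C)cccc2C
F2 | step 5 | [8-bromo-tetra-O-benzylepicatechin]-(4β→6)-[8-bromo-4β-(2,6-dimethylphenylsulfanyl)-tetra-O-benzylepicatechin] | c1ccccc1COc2cc(OCc3ccccc3)c3c(c2Br)O[C@H](c2ccc(OCc4ccccc4)c(OCc4ccccc4)c2)[C@H](O)[C@H]3c2c(OCc4ccccc4)c(Br)c3c(c2OCc4ccccc4)[C@H](Sc5c(C)cccc5C)[C@@H](O)[C@@H](c2ccc(OCc4ccccc4)c(OCc4ccccc4)c2)O3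
F3 | step 8 | 4β-(2-ethoxyethoxy)-5,7,3',4'-tetra-O-benzylepicatechin | c1ccccc1COc2cc(OCc3ccccc3)c3c(c2)O[C@H](c2ccc(OCc4ccccc4)c(OCc4ccccc4)c2)[C@H](O)[C@H]3OCCOCC
F4 | step 8 | 8-iodo-4β-(2-ethoxyethoxy)-5,7,3',4'-tetra-O-benzylepicatechin | c1ccccc1COc2cc(OCc3ccccc3)c3c(c2I)O[C@H](c2ccc(OCc4ccccc4)c(OCc4ccccc4)c2)[C@H](O)[C@H]3OCCOCC
F5 | step 8 | [8-iodo-tetra-O-benzylepicatechin]-(4β→6)-[8-bromo-tetra-O-benzylepicatechin] | c1ccccc1COc2cc(OCc3ccccc3)c3c(c2I)O[C@H](c2ccc(OCc4ccccc4)c(OCc4ccccc4)c2)[C@H](O)[C@H]3c2c(OCc4ccccc4)c(Br)c3c(c2OCc4ccccc4)C[C@@H](O)[C@@H](c2ccc(OCc4ccccc4)c(OCc4ccccc4)c2)O3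
F6 | step 8 | [tetra-O-benzylepicatechin]-(4β→6)-[8-bromo-tetra-O-benzylepicatechin] | c1ccccc1COc2cc(OCc3ccccc3)c3c(c2)O[C@H](c2ccc(OCc4ccccc4)c(OCc4ccccc4)c2)[C@H](O)[C@H]3c2c(OCc4ccccc4)c(Br)c3c(c2OCc4ccccc4)C[C@@H](O)[C@@H](c2ccc(OCc4ccccc4)c(OCc4ccccc4)c2)O3
F7 | step 9 | bromine-free hexadeca-O-benzyl tetramer linked (4β→6) then (4β→8) then (4β→6) | c1ccccc1COc2cc(OCc3ccccc3)c3c(c2)O[C@H](c2ccc(OCc4ccccc4)c(OCc4ccccc4)c2)[C@H](O)[C@H]3c2c(OCc4ccccc4)cc3c(c2OCc4ccccc4)[C@H](c5c(OCc4ccccc4)cc(OCc4ccccc4)c6c5O[C@H](c5ccc(OCc4ccccc4)c(OCc4ccccc4)c5)[C@H](O)[C@H]6c5c(OCc4ccccc4)cc6c(c5OCc4ccccc4)C[C@@H](O)[C@@H](c5ccc(OCc4ccccc4)c(OCc4ccccc4)c5)O6)[C@@H](O)[C@@H](c2ccc(OCc4ccccc4)c(OCc4ccccc4)c2)O3
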